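Compound numbers are fixed first and used throughout: 1–26 are the compounds of the route (26 is the target), F1–F14 belong to fallbacks, A1–A3 to the strategies that were turned down.

## Analysis of the target

The target is a sesquineolignan built from a 7-methoxy-2,3-dihydrobenzofuran (benzo ring C, dihydrofuran ring D; O1, C2, C3, C3a, C4–C7, C7a) with a guaiacyl ring E on C2 and CH2OH on C3. C5 of that unit carries an oxolane (ring B; O1', C2'–C5'): C2' is bonded to C5, C3' bears CH2OH, and C4' bears a tertiary hydroxyl and the 4-hydroxy-3-methoxybenzyl group (ring A). There are five stereocentres in two clusters. C2 and C3 are both R, which places the aryl group and CH2OH cis on ring D. C2' (R), C3' (R) and C4' (S) place aryl, CH2OH and benzyl on one face of ring B and the hydroxyl with H-2' and H-3' on the other. Ring C separates the clusters, so neither can steer the other and each needs its own source of absolute control. The cis ring D is the less stable diastereomer, and C2–O1 and C2'–O1' are para-oxygenated benzylic ethers that ionise in acid; once the ring E phenol is free, C2–O1 can also open to a quinone methide under base. The difficulty is therefore the contra-thermodynamic cis C2/C3 pair, the all-cis ring B with its fully substituted carbinol, and an endgame that must stay close to neutral. The strategy rests on one feature: C3 carries CH2OH and is bonded to arene carbon C3a, whose neighbour C7a carries O1. That array (aryl C–C(CH2O)–C–O–aryl) is what remains when an aryl carbanion ortho to an ether oxygen opens a terminal epoxide at its inner carbon.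

## Retrosynthetic reasoning

**26 back to 24.** The two phenols are unmasked last from dibenzyl ether 25 by neutral hydrogenolysis, because neither acid nor base is safe once ring E is a free phenol. The C3' hydroxymethyl group of 25 is the reduced form of the ester in 24, and the same hydride step removes the pivalate on the C3 side chain, so no separate deprotection is spent.

**24 back to 23.** The C2'–H and C3'–H bonds are cut, giving the 4,5-dihydrofuran 23. Adding both hydrogens from the face of the C4' hydroxyl makes the three carbon substituents cis, so the single centre C4' dictates C2' and C3'.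

**23 back to 17 and 21.** Ring B is cut at C3'–C4' and O1'–C5'. This gives β-ketoester 17 and chloroketone 21, joined in the forward sense by an interrupted Feist–Benary annulation (aldol, then O-alkylation, no dehydration). The cut is convergent and brings ring A in with its benzylic carbon already in place. The forward reaction must choose the face of the ketone of 21 under catalyst control, since C2 and C3 are too remote to help.

**17 back to 14.** The C5 side chain is shortened by two carbons to aldehyde 16 (Roskamp homologation forward). The aldehyde is carried as the dimethyl acetal 15/14 so that it survives an aryllithium. The primary alcohol of 14 is capped as a pivalate because that ester falls off in the ester reduction later.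

**14 back to 12 (key disconnection).** The C3–C3a bond is cut. Arene carbon C3a becomes a carbanion made from the C–Br bond of 12, and C3 becomes the inner carbon of a terminal epoxide whose oxygen ends as the CH2OH oxygen. This cut closes ring D and creates C3 in the same event. Because the opening is an SN2 inversion, the cis relation is encoded in the relative configuration of 12 and does not depend on ring thermodynamics.

**12 back to 8.** The threo epoxy ether 12 comes from the erythro diol 8 by closing the epoxide from the primary oxygen onto C2 (benzoate 9, mesylate 10). This inverts the carbinol carbon, which is needed because the route to 8 delivers the erythro relation.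

**8 back to 5 and 7.** The benzylic C–O(aryl) bond is cut: phenol 7 opens epoxy alcohol 5 at its benzylic carbon with inversion. A phenoxide SN2 opening without Lewis acid is used so that the electron-rich benzylic carbon never becomes a cation.

**5, 7 and 21 back to purchased materials.** 5 comes from allylic alcohol 4 by reagent-controlled epoxidation, and 4 from aldehyde 1 and phosphonate 2 via ester 3. 7 is the dimethyl acetal of 6. 21 comes from acid 18 by one-carbon chain extension through 19 and 20.

## Alternatives that were turned down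

**Alternative 1:** Ring B is cut at C2'–C3' and O1'–C5'. An aldehyde of the kind of 16 would be allylated under a chiral phosphoric acid by a trisubstituted allylboron reagent carrying a chloromethyl and a silyloxymethyl group, and KOt-Bu would then close the new alkoxide onto the allylic chloride to give the 4-methylideneoxolane A1.
- **For:** a closed six-membered transition state turns olefin geometry into the cis C2'/C3' relation and the catalyst fixes the absolute sense. C4' could afterwards be built under substrate control from the neighbouring C3' substituent. On control of C4' this is stronger than the annulation chosen here.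
- **Against:** A1 already contains the finished cis ring D, so this plan only replaces the way ring B is made and says nothing about the hardest element, the cis C2/C3 pair. The boron reagent needs several steps and a defined double-bond geometry. A1 still lacks ring A and the carbinol, which costs at least an oxidation of the exocyclic alkene and an aryl-metal opening, each with its own facial or regiochemical question.
- **Comparison:** the chosen route reaches the all-cis ring B from 17 in two operations with ring A attached. It accepts weaker precedent at C4' and covers that with a fallback.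

**Alternative 2:** The C2–C3 bond of ring D is cut and formed last. The diazo precursor of A2 would lose N2 on Rh2(S-PTTL)4, and the carbenoid would insert into the C–H bond of the ring E benzyl ether in a 1,5-fashion to give the cis ester A2.
- **For:** cis-selective, enantioselective 1,5-insertion into benzylic ethers is well established. It sets C2 and C3 in one catalytic step and brings ring E in as a simple benzyl ether. That precedent is at least as strong as the one behind the chosen ring closure.
- **Against:** the step is run on a substrate that already holds three stereocentres, so catalyst and substrate may be mismatched. The substrate offers other electron-rich arenes and α-oxygenated C–H bonds and needs four silyl ethers. A2 is a cis ester next to an arene, which epimerises to trans with traces of base and still needs reduction and global desilylation.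
- **Comparison:** the chosen route sets C3 by a stereospecific substitution with no catalyst matching and reaches the alcohol oxidation level directly. The same C–H insertion is kept in reserve, moved to an early simple substrate, as the fallback for the key step.

**Alternative 3:** The O1–C7a bond is cut. The secondary benzylic alkoxide of an open-chain bromo alcohol would be arylated intramolecularly with CuI, 3,4,7,8-tetramethyl-1,10-phenanthroline and Cs2CO3 to give A3, with retention because no bond at a stereocentre is touched.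
- **For:** the ring closure is stereochemically innocent and tolerates groups an aryllithium would not. On functional-group tolerance it is stronger than the chosen step.
- **Against:** both C2 and C3 must be set beforehand in an acyclic precursor, which lengthens the route. A3 has no carbon at C5, so ring B would need a later electrophilic formylation of the acid-labile cis ring D, in competition with C4 and C6. Ring E is held as a tosylate that must later be exchanged.
- **Comparison:** the chosen route carries the C5 carbon from the start as an acetal and creates C3 in the ring-closing event.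

Key step: step 9

Remark: 1 and 18, the O-benzyl ethers of vanillin and of homovanillic acid, are taken as purchased (each is otherwise one benzylation away).

## Route

Step 1
Reactants: 1 4-(benzyloxy)-3-methoxybenzaldehyde; 2 triethyl phosphonoacetate
Product: 3 ethyl (2E)-3-[4-(benzyloxy)-3-methoxyphenyl]prop-2-enoate
Conditions: NaH, THF, 0 °C to rt
Reagents that add atoms: none
Why: Horner–Wadsworth–Emmons olefination; the stabilised phosphonate anion gives the E-alkene that the later epoxidation needs.

Step 2
Reactants: 3 ethyl (2E)-3-[4-(benzyloxy)-3-methoxyphenyl]prop-2-enoate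
Product: 4 (2E)-3-[4-(benzyloxy)-3-methoxyphenyl]prop-2-en-1-ol
Conditions: i-Bu2AlH (2.2 equiv), CH2Cl2, −78 °C; aq. KNaC4H4O6
Reagents that add atoms: none
Why: 1,2-reduction of a conjugated ester to the allylic alcohol by an aluminium hydride; the double bond and the benzyl ether are not touched.

Step 3
Reactants: 4 (2E)-3-[4-(benzyloxy)-3-methoxyphenyl]prop-2-en-1-ol
Product: 5 [(2R,3R)-3-[4-(benzyloxy)-3-methoxyphenyl]oxiran-2-yl]methanol
Conditions: Ti(OiPr)4 (10 mol %), D-(−)-diisopropyl tartrate (12 mol %), t-BuOOH (2 equiv), 4 Å molecular sieves, CH2Cl2, −25 °C; cold aq. NaOH–NaCl work-up; used crude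
Reagents that add atoms: tert-butyl hydroperoxide CC(C)(C)OO
Why: Sharpless asymmetric epoxidation; with the D-tartrate the oxygen is delivered to the face of the E-allylic alcohol that gives the (2R,3R)-epoxide, setting both carbons under reagent control. The product is an electron-rich benzylic epoxide, so it is kept cold, worked up under base and not chromatographed.

Step 4
Reactants: 6 3-bromo-4-hydroxy-5-methoxybenzaldehyde (5-bromovanillin)
Product: 7 2-bromo-4-(dimethoxymethyl)-6-methoxyphenol
Conditions: HC(OMe)3 (3 equiv), MeOH, p-TsOH·H2O (1 mol %), rt; NaOMe quench, concentrate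
Reagents that add atoms: trimethyl orthoformate COC(OC)OC; methanol CO
Why: Acid-catalysed acetalisation with the orthoester as water scavenger. The acetal protects the aldehyde carbon from the later organolithium and removes the para-carbonyl that would weaken the phenoxide as a nucleophile.

Step 5
Reactants: 5 [(2R,3R)-3-[4-(benzyloxy)-3-methoxyphenyl]oxiran-2-yl]methanol; 7 2-bromo-4-(dimethoxymethyl)-6-methoxyphenol
Product: 8 (2R,3S)-3-[4-(benzyloxy)-3-methoxyphenyl]-3-[2-bromo-4-(dimethoxymethyl)-6-methoxyphenoxy]propane-1,2-diol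
Conditions: 7 (2 equiv), Cs2CO3 (1 equiv), DMF, 60 °C
Reagents that add atoms: none
Why: SN2 opening of a 3-aryl-2,3-epoxy alcohol by a phenoxide at the activated benzylic carbon, with inversion there (R to S) and retention at C2, giving the erythro diol. No Lewis acid is present, so the benzylic carbon is not ionised, and the excess phenol keeps alkoxide concentration low so that epoxide migration does not compete.

Step 6
Reactants: 8 (2R,3S)-3-[4-(benzyloxy)-3-methoxyphenyl]-3-[2-bromo-4-(dimethoxymethyl)-6-methoxyphenoxy]propane-1,2-diol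
Product: 9 (2R,3S)-3-[4-(benzyloxy)-3-methoxyphenyl]-3-[2-bromo-4-(dimethoxymethyl)-6-methoxyphenoxy]-2-hydroxypropyl benzoate
Conditions: BzCl (1.05 equiv), pyridine, CH2Cl2, −20 to 0 °C
Reagents that add atoms: benzoyl chloride O=C(Cl)c1ccccc1
Why: Selective acylation of the primary hydroxyl of a 1,2-diol; the secondary hydroxyl sits next to the crowded diaryl-substituted carbon and reacts far more slowly.

Step 7
Reactants: 9 (2R,3S)-3-[4-(benzyloxy)-3-methoxyphenyl]-3-[2-bromo-4-(dimethoxymethyl)-6-methoxyphenoxy]-2-hydroxypropyl benzoate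
Product: 10 (2R,3S)-3-[4-(benzyloxy)-3-methoxyphenyl]-3-[2-bromo-4-(dimethoxymethyl)-6-methoxyphenoxy]-2-[(methanesulfonyl)oxy]propyl benzoate
Conditions: MsCl (1.5 equiv), Et3N (2 equiv), CH2Cl2, 0 °C
Reagents that add atoms: methanesulfonyl chloride CS(=O)(=O)Cl
Why: Sulfonylation of the secondary alcohol with retention (the C–O bond is not touched); it turns C2 into the electrophilic centre for the epoxide closure.

Step 8
Reactants: 10 (2R,3S)-3-[4-(benzyloxy)-3-methoxyphenyl]-3-[2-bromo-4-(dimethoxymethyl)-6-methoxyphenoxy]-2-[(methanesulfonyl)oxy]propyl benzoate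
Product: 12 (2S)-2-{(S)-[4-(benzyloxy)-3-methoxyphenyl][2-bromo-4-(dimethoxymethyl)-6-methoxyphenoxy]methyl}oxirane (threo), via hydroxy mesylate 11 (not isolated)
Conditions: K2CO3 (2 equiv), MeOH, 0 °C to rt
Reagents that add atoms: none
Why: Methanolysis of the benzoate frees the primary alkoxide, which displaces the neighbouring mesylate in a 3-exo-tet SN2 closure; this inverts the carbinol carbon and converts the erythro diol pattern into the threo epoxy ether, while the benzylic centre and the acetal are untouched.

Step 9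
Reactants: 12 (2S)-2-{(S)-[4-(benzyloxy)-3-methoxyphenyl][2-bromo-4-(dimethoxymethyl)-6-methoxyphenoxy]methyl}oxirane
Product: 14 [(2R,3R)-2-[4-(benzyloxy)-3-methoxyphenyl]-5-(dimethoxymethyl)-7-methoxy-2,3-dihydro-1-benzofuran-3-yl]methanol (cis), via aryllithium 13 (not isolated)
Conditions: n-BuLi (1.05 equiv), THF, −78 °C, then −78 to −20 °C; pH 7 phosphate buffer
Reagents that add atoms: none
Why: Bromine–lithium exchange at −78 °C is faster than addition of n-BuLi to the epoxide or proton abstraction and gives aryllithium 13. Its carbanion lies in the arene plane ortho to the ether oxygen and reaches the inner epoxide carbon through a five-membered transition state, so ring D closes in the 5-exo-tet mode and the C3–C3a bond forms; attack at the terminal carbon would be the 6-endo mode. The closest known reaction is the Parham cyclisation of ortho-lithiated aryl glycidyl ethers to 3-(hydroxymethyl)-2,3-dihydrobenzofurans. The new ring stereocentre C3 is controlled by the substrate alone: the opening is an SN2 inversion at the (S)-epoxide carbon, and C2 is not involved. Because 12 is the threo isomer, inversion places CH2O− and the C2 aryl group cis. The step needs exo over endo opening, which the absence of any Lewis acid other than lithium and the shorter tether to the inner carbon secure. It also needs exchange to outrun deprotonation of the benzylic O–CH, which the bromide and the low temperature secure. The acetal protects the future aldehyde carbon, and the neutral quench protects the acetal.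

Step 10
Reactants: 14 [(2R,3R)-2-[4-(benzyloxy)-3-methoxyphenyl]-5-(dimethoxymethyl)-7-methoxy-2,3-dihydro-1-benzofuran-3-yl]methanol
Product: 15 [(2R,3R)-2-[4-(benzyloxy)-3-methoxyphenyl]-5-(dimethoxymethyl)-7-methoxy-2,3-dihydro-1-benzofuran-3-yl]methyl 2,2-dimethylpropanoate
Conditions: PivCl (1.3 equiv), pyridine, DMAP (5 mol %), CH2Cl2, 0 °C to rt
Reagents that add atoms: pivaloyl chloride CC(C)(C)C(=O)Cl
Why: Acylation of the primary alcohol; the pivalate withstands the Lewis acid, amine base and hydrogenation ahead and is removed by the hydride that reduces the ester in step 16.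

Step 11
Reactants: 15 [(2R,3R)-2-[4-(benzyloxy)-3-methoxyphenyl]-5-(dimethoxymethyl)-7-methoxy-2,3-dihydro-1-benzofuran-3-yl]methyl 2,2-dimethylpropanoate
Product: 16 [(2R,3R)-2-[4-(benzyloxy)-3-methoxyphenyl]-5-formyl-7-methoxy-2,3-dihydro-1-benzofuran-3-yl]methyl 2,2-dimethylpropanoate
Conditions: PPTS (10 mol %), acetone–H2O (9:1), rt
Reagents that add atoms: water O
Why: Hydrolysis of an electron-rich aryl dimethyl acetal needs only a weak acid, which is too mild to ionise the benzylic C2–O1 bond of the cis ring.

Step 12
Reactants: 16 [(2R,3R)-2-[4-(benzyloxy)-3-methoxyphenyl]-5-formyl-7-methoxy-2,3-dihydro-1-benzofuran-3-yl]methyl 2,2-dimethylpropanoate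
Product: 17 ethyl 3-[(2R,3R)-2-[4-(benzyloxy)-3-methoxyphenyl]-3-{[(2,2-dimethylpropanoyl)oxy]methyl}-7-methoxy-2,3-dihydro-1-benzofuran-5-yl]-3-oxopropanoate
Conditions: N2CHCO2Et (1.5 equiv), SnCl2 (10 mol %), CH2Cl2, rt
Reagents that add atoms: ethyl diazoacetate CCOC(=O)C=[N+]=[N-]
Why: Roskamp homologation; the diazo ester adds to the tin-activated aldehyde and a 1,2-hydride shift with loss of N2 gives the β-ketoester in one step under weakly Lewis-acidic conditions.

Step 13
Reactants: 18 [4-(benzyloxy)-3-methoxyphenyl]acetic acid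
Product: 21 1-[4-(benzyloxy)-3-methoxyphenyl]-3-chloropropan-2-one, via acid chloride 19 (not isolated), via diazoketone 20 (not isolated)
Conditions: (COCl)2, DMF (cat.), CH2Cl2, 0 °C to rt; evaporate; Me3SiCHN2 (2 equiv), THF–MeCN, 0 °C; HCl (4 M in dioxane), 0 °C
Reagents that add atoms: trimethylsilyldiazomethane C[Si](C)(C)C=[N+]=[N-]; hydrogen chloride Cl
Why: Acylation of the diazoalkane by the acid chloride gives the diazoketone, and HCl converts it into the chloromethyl ketone with loss of N2 (Nierenstein-type sequence); no amine base is used, so the arylacetyl chloride does not form a ketene.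

Step 14
Reactants: 17 ethyl 3-[(2R,3R)-2-[4-(benzyloxy)-3-methoxyphenyl]-3-{[(2,2-dimethylpropanoyl)oxy]methyl}-7-methoxy-2,3-dihydro-1-benzofuran-5-yl]-3-oxopropanoate; 21 1-[4-(benzyloxy)-3-methoxyphenyl]-3-chloropropan-2-one
Product: 23 ethyl (4S)-4-{[4-(benzyloxy)-3-methoxyphenyl]methyl}-2-[(2R,3R)-2-[4-(benzyloxy)-3-methoxyphenyl]-3-{[(2,2-dimethylpropanoyl)oxy]methyl}-7-methoxy-2,3-dihydro-1-benzofuran-5-yl]-4-hydroxy-4,5-dihydrofuran-3-carboxylate, via aldol chlorohydrin 22 (not isolated)
Conditions: 21 (1.3 equiv), (DHQD)2PYR (10 mol %), 1,8-bis(dimethylamino)naphthalene (1.1 equiv), THF, −40 °C to rt; chromatography on Et3N-washed silica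
Reagents that add atoms: none
Why: Proposed new method: the quinuclidine nitrogen of the bis-cinchona ether deprotonates 17, the chiral ammonium enolate adds through carbon to the ketone of 21 (aldol), and the enol oxygen then displaces chloride in a 5-exo-tet closure without dehydration, which forms C3'–C4' and O1'–C5' and sets C4' under catalyst control because C2 and C3 are too remote to help; the closest known reaction is the cinchona-catalysed asymmetric interrupted Feist–Benary annulation of 1,3-dicarbonyls with bromopyruvates and α-sulfonyloxy aryl ketones, whereas face selection on a ketone flanked by CH2Cl and CH2Ar has not been shown and is expected to rest on the size difference of the two groups and on hydrogen bonding of the ammonium N–H to carbonyl and chlorine; the sense of induction must be read on the first run (the C4' epimer is a diastereomer) and the pseudo-enantiomer (DHQ)2PYR taken if it is the wrong one; chloride as leaving group keeps direct C-alkylation slow.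

Step 15
Reactants: 23 ethyl (4S)-4-{[4-(benzyloxy)-3-methoxyphenyl]methyl}-2-[(2R,3R)-2-[4-(benzyloxy)-3-methoxyphenyl]-3-{[(2,2-dimethylpropanoyl)oxy]methyl}-7-methoxy-2,3-dihydro-1-benzofuran-5-yl]-4-hydroxy-4,5-dihydrofuran-3-carboxylate
Product: 24 ethyl (2R,3R,4S)-4-{[4-(benzyloxy)-3-methoxyphenyl]methyl}-2-[(2R,3R)-2-[4-(benzyloxy)-3-methoxyphenyl]-3-{[(2,2-dimethylpropanoyl)oxy]methyl}-7-methoxy-2,3-dihydro-1-benzofuran-5-yl]-4-hydroxyoxolane-3-carboxylate
Conditions: H2 (1–4 bar), [Ir(cod)(PCy3)(py)]PF6 (5 mol %), CH2Cl2, rt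
Reagents that add atoms: none
Why: Hydroxyl-directed homogeneous hydrogenation; the tertiary C4' hydroxyl binds the cationic iridium and both hydrogens are delivered to its face, so H-2' and H-3' end up cis to OH and aryl, ester and benzyl all cis (C2' and C3' set by substrate control from C4'). The benzyl group shields the opposite face, which points the same way, and this catalyst leaves benzyl ethers intact.

Step 16
Reactants: 24 ethyl (2R,3R,4S)-4-{[4-(benzyloxy)-3-methoxyphenyl]methyl}-2-[(2R,3R)-2-[4-(benzyloxy)-3-methoxyphenyl]-3-{[(2,2-dimethylpropanoyl)oxy]methyl}-7-methoxy-2,3-dihydro-1-benzofuran-5-yl]-4-hydroxyoxolane-3-carboxylate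
Product: 25 (3S,4R,5R)-5-[(2R,3R)-2-[4-(benzyloxy)-3-methoxyphenyl]-3-(hydroxymethyl)-7-methoxy-2,3-dihydro-1-benzofuran-5-yl]-3-{[4-(benzyloxy)-3-methoxyphenyl]methyl}-4-(hydroxymethyl)oxolan-3-ol
Conditions: LiAlH4 (4 equiv), THF, −20 to 0 °C; aq. KNaC4H4O6
Reagents that add atoms: none
Why: Hydride reduction of the ethyl ester to the C3' hydroxymethyl group with concurrent cleavage of the pivalate; the low temperature lets reduction outrun epimerisation at C3' and retro-aldol opening of the β-hydroxy ester.

Step 17
Reactants: 25 (3S,4R,5R)-5-[(2R,3R)-2-[4-(benzyloxy)-3-methoxyphenyl]-3-(hydroxymethyl)-7-methoxy-2,3-dihydro-1-benzofuran-5-yl]-3-{[4-(benzyloxy)-3-methoxyphenyl]methyl}-4-(hydroxymethyl)oxolan-3-ol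
Product: 26 (3S,4R,5R)-5-[(2R,3R)-2-(4-hydroxy-3-methoxyphenyl)-3-(hydroxymethyl)-7-methoxy-2,3-dihydro-1-benzofuran-5-yl]-3-[(4-hydroxy-3-methoxyphenyl)methyl]-4-(hydroxymethyl)oxolan-3-ol (CNP0284796.1)
Conditions: H2 (1 bar), Pd/C (10 % Pd), EtOAc–MeOH, rt; stopped when 25 is consumed
Reagents that add atoms: none
Why: Hydrogenolysis of the two aryl benzyl ethers, which cleave much faster than the cyclic benzylic ethers C2–O1 and C2'–O1'; the medium is neutral, so the cis ring D with its now free para-phenol is exposed to neither acid nor base.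

## Compound list

1 | 4-(benzyloxy)-3-methoxybenzaldehyde | COc1cc(C=O)ccc1OCc1ccccc1 | starting material
2 | triethyl phosphonoacetate | CCOC(=O)CP(=O)(OCC)OCC | starting material
3 | ethyl (2E)-3-[4-(benzyloxy)-3-methoxyphenyl]prop-2-enoate | CCOC(=O)/C=C/c1ccc(OCc2ccccc2)c(OC)c1 | intermediate
4 | (2E)-3-[4-(benzyloxy)-3-methoxyphenyl]prop-2-en-1-ol | OC/C=C/c1ccc(OCc2ccccc2)c(OC)c1 | intermediate
5 | [(2R,3R)-3-[4-(benzyloxy)-3-methoxyphenyl]oxiran-2-yl]methanol | OC[C@H]1O[C@@H]1c1ccc(OCc2ccccc2)c(OC)c1 | intermediate
6 | 3-bromo-4-hydroxy-5-methoxybenzaldehyde (5-bromovanillin) | COc1cc(C=O)cc(Br)c1O | starting material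
7 | 2-bromo-4-(dimethoxymethyl)-6-methoxyphenol | COC(OC)c1cc(OC)c(O)c(Br)c1 | intermediate
8 | (2R,3S)-3-[4-(benzyloxy)-3-methoxyphenyl]-3-[2-bromo-4-(dimethoxymethyl)-6-methoxyphenoxy]propane-1,2-diol | COC(OC)c1cc(OC)c(O[C@@H](c2ccc(OCc3ccccc3)c(OC)c2)[C@H](O)CO)c(Br)c1 | intermediate
9 | (2R,3S)-3-[4-(benzyloxy)-3-methoxyphenyl]-3-[2-bromo-4-(dimethoxymethyl)-6-methoxyphenoxy]-2-hydroxypropyl benzoate | COC(OC)c1cc(OC)c(O[C@@H](c2ccc(OCc3ccccc3)c(OC)c2)[C@H](O)COC(=O)c2ccccc2)c(Br)c1 | intermediate
10 | (2R,3S)-3-[4-(benzyloxy)-3-methoxyphenyl]-3-[2-bromo-4-(dimethoxymethyl)-6-methoxyphenoxy]-2-[(methanesulfonyl)oxy]propyl benzoate | COC(OC)c1cc(OC)c(O[C@@H](c2ccc(OCc3ccccc3)c(OC)c2)[C@H](OS(C)(=O)=O)COC(=O)c2ccccc2)c(Br)c1 | intermediate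
11 | (2R,3S)-3-[4-(benzyloxy)-3-methoxyphenyl]-3-[2-bromo-4-(dimethoxymethyl)-6-methoxyphenoxy]-1-hydroxypropan-2-yl methanesulfonate | COC(OC)c1cc(OC)c(O[C@@H](c2ccc(OCc3ccccc3)c(OC)c2)[C@H](OS(C)(=O)=O)CO)c(Br)c1 | intermediate (not isolated)
12 | (2S)-2-{(S)-[4-(benzyloxy)-3-methoxyphenyl][2-bromo-4-(dimethoxymethyl)-6-methoxyphenoxy]methyl}oxirane | COC(OC)c1cc(OC)c(O[C@@H](c2ccc(OCc3ccccc3)c(OC)c2)[C@@H]2CO2)c(Br)c1 | intermediate
13 | 2-{(S)-[4-(benzyloxy)-3-methoxyphenyl][(2S)-oxiran-2-yl]methoxy}-5-(dimethoxymethyl)-3-methoxyphenyllithium | [Li]c1cc(C(OC)OC)cc(OC)c1O[C@@H](c1ccc(OCc2ccccc2)c(OC)c1)[C@@H]1CO1 | intermediate (not isolated)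
14 | [(2R,3R)-2-[4-(benzyloxy)-3-methoxyphenyl]-5-(dimethoxymethyl)-7-methoxy-2,3-dihydro-1-benzofuran-3-yl]methanol | COC(OC)c1cc(OC)c2c(c1)[C@H](CO)[C@H](c1ccc(OCc3ccccc3)c(OC)c1)O2 | intermediate
15 | [(2R,3R)-2-[4-(benzyloxy)-3-methoxyphenyl]-5-(dimethoxymethyl)-7-methoxy-2,3-dihydro-1-benzofuran-3-yl]methyl 2,2-dimethylpropanoate | COC(OC)c1cc(OC)c2c(c1)[C@H](COC(=O)C(C)(C)C)[C@H](c1ccc(OCc3ccccc3)c(OC)c1)O2 | intermediate
16 | [(2R,3R)-2-[4-(benzyloxy)-3-methoxyphenyl]-5-formyl-7-methoxy-2,3-dihydro-1-benzofuran-3-yl]methyl 2,2-dimethylpropanoate | O=Cc1cc(OC)c2c(c1)[C@H](COC(=O)C(C)(C)C)[C@H](c1ccc(OCc3ccccc3)c(OC)c1)O2 | intermediate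
17 | ethyl 3-[(2R,3R)-2-[4-(benzyloxy)-3-methoxyphenyl]-3-{[(2,2-dimethylpropanoyl)oxy]methyl}-7-methoxy-2,3-dihydro-1-benzofuran-5-yl]-3-oxopropanoate | CCOC(=O)CC(=O)c1cc(OC)c2c(c1)[C@H](COC(=O)C(C)(C)C)[C@H](c1ccc(OCc3ccccc3)c(OC)c1)O2 | intermediate
18 | [4-(benzyloxy)-3-methoxyphenyl]acetic acid | COc1cc(CC(=O)O)ccc1OCc1ccccc1 | starting material
19 | [4-(benzyloxy)-3-methoxyphenyl]acetyl chloride | COc1cc(CC(=O)Cl)ccc1OCc1ccccc1 | intermediate (not isolated)
20 | 1-[4-(benzyloxy)-3-methoxyphenyl]-3-diazopropan-2-one | COc1cc(CC(=O)C=[N+]=[N-])ccc1OCc1ccccc1 | intermediate (not isolated)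
21 | 1-[4-(benzyloxy)-3-methoxyphenyl]-3-chloropropan-2-one | COc1cc(CC(=O)CCl)ccc1OCc1ccccc1 | intermediate
22 | ethyl (3S)-2-{[(2R,3R)-2-[4-(benzyloxy)-3-methoxyphenyl]-3-{[(2,2-dimethylpropanoyl)oxy]methyl}-7-methoxy-2,3-dihydro-1-benzofuran-5-yl]carbonyl}-4-[4-(benzyloxy)-3-methoxyphenyl]-3-(chloromethyl)-3-hydroxybutanoate (C2 enolisable, not defined) | CCOC(=O)C(C(=O)c1cc(OC)c2c(c1)[C@H](COC(=O)C(C)(C)C)[C@H](c1ccc(OCc3ccccc3)c(OC)c1)O2)[C@](O)(CCl)Cc1ccc(OCc2ccccc2)c(OC)c1 | intermediate (not isolated)
23 | ethyl (4S)-4-{[4-(benzyloxy)-3-methoxyphenyl]methyl}-2-[(2R,3R)-2-[4-(benzyloxy)-3-methoxyphenyl]-3-{[(2,2-dimethylpropanoyl)oxy]methyl}-7-methoxy-2,3-dihydro-1-benzofuran-5-yl]-4-hydroxy-4,5-dihydrofuran-3-carboxylate | CCOC(=O)C1=C(c2cc(OC)c3c(c2)[C@H](COC(=O)C(C)(C)C)[C@H](c2ccc(OCc4ccccc4)c(OC)c2)O3)OC[C@]1(O)Cc1ccc(OCc2ccccc2)c(OC)c1 | intermediate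
24 | ethyl (2R,3R,4S)-4-{[4-(benzyloxy)-3-methoxyphenyl]methyl}-2-[(2R,3R)-2-[4-(benzyloxy)-3-methoxyphenyl]-3-{[(2,2-dimethylpropanoyl)oxy]methyl}-7-methoxy-2,3-dihydro-1-benzofuran-5-yl]-4-hydroxyoxolane-3-carboxylate | CCOC(=O)[C@@H]1[C@H](c2cc(OC)c3c(c2)[C@H](COC(=O)C(C)(C)C)[C@H](c2ccc(OCc4ccccc4)c(OC)c2)O3)OC[C@]1(O)Cc1ccc(OCc2ccccc2)c(OC)c1 | intermediate
25 | (3S,4R,5R)-5-[(2R,3R)-2-[4-(benzyloxy)-3-methoxyphenyl]-3-(hydroxymethyl)-7-methoxy-2,3-dihydro-1-benzofuran-5-yl]-3-{[4-(benzyloxy)-3-methoxyphenyl]methyl}-4-(hydroxymethyl)oxolan-3-ol | COc1cc(C[C@@]2(O)CO[C@@H](c3cc(OC)c4c(c3)[C@H](CO)[C@H](c3ccc(OCc5ccccc5)c(OC)c3)O4)[C@H]2CO)ccc1OCc1ccccc1 | intermediate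
26 | (3S,4R,5R)-5-[(2R,3R)-2-(4-hydroxy-3-methoxyphenyl)-3-(hydroxymethyl)-7-methoxy-2,3-dihydro-1-benzofuran-5-yl]-3-[(4-hydroxy-3-methoxyphenyl)methyl]-4-(hydroxymethyl)oxolan-3-ol | COc1cc(C[C@@]2(O)CO[C@@H](c3cc(OC)c4c(c3)[C@H](CO)[C@H](c3ccc(O)c(OC)c3)O4)[C@H]2CO)ccc1O | target

## Step count and least certain steps

Total: 17 steps. Longest linear sequence: 15 steps (steps 1–3, 5–12 and 14–17). Steps 4 and 13 are side branches.

**Step 14 (annulation, new in its asymmetric form).** The most likely failure is poor facial selectivity at the ketone of 21, whose two flanking groups are both methylene groups, so that both C4' configurations form. Slow ring closure with chloride could also leave time for retro-aldol and loss of selectivity, and acid on work-up could dehydrate the product towards the furan.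

The fallback sets out from 17 and comes back at 24. It uses the electrophile for which the asymmetric annulation is established. 17 is condensed with ethyl bromopyruvate under the same kind of amine catalysis, using (DHQ)2PYR or (DHQD)2PYR (pseudo-enantiomer chosen for the configuration needed at C4'), to give the diethyl (4S)-4-hydroxy-4,5-dihydrofuran-3,4-dicarboxylate F1, in which an ester stands where the benzyl group will be. Hydroxyl-directed hydrogenation as in step 15 gives the all-cis oxolane diester F2. BH3·SMe2 with catalytic NaBH4 reduces only the ester next to the hydroxyl and gives the 1,2-diol F3. TsCl, Et3N and catalytic Bu2SnO sulfonylate the primary hydroxyl to the tosylate F4, which DBU closes to the spiro-epoxide F5. The aryl Grignard reagent F6 (from 4-(benzyloxy)-1-bromo-3-methoxybenzene and Mg) with CuI (10 mol %) at −30 °C opens F5 at its CH2 group and gives 24.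

**Step 9 (key step).** Three processes could defeat it: proton transfer from the benzylic O–CH to the aryllithium (net debromination), opening at the terminal epoxide carbon in the 6-endo mode, and a slow closure because the cis product forces the aryl group and the CH2O arm together in the transition state, so that warming lets intermolecular reactions in.

The fallback sets out from 7 and comes back at 14. It forms C2–C3 in place of C3–C3a. Mitsunobu etherification of 7 with 4-(benzyloxy)-3-methoxybenzyl alcohol (PPh3, DIAD) gives the benzyl aryl ether F7. Coupling with BrZnCH2CO2t-Bu (Pd2(dba)3, XPhos, THF, 60 °C) gives the tert-butyl arylacetate F8. Diazo transfer (p-acetamidobenzenesulfonyl azide, DBU) gives the aryl diazoacetate F9. Rh2(S-PTTL)4 (1 mol %, toluene, −60 °C) effects 1,5-insertion of the carbenoid into the benzylic ether C–H bond and gives the cis tert-butyl (2R,3S)-2,3-dihydrobenzofuran-3-carboxylate F10. LiAlH4 at −78 °C reduces it to 14 before the cis ester can epimerise.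

**Step 3 (epoxidation).** The electron-rich benzylic epoxide may be opened at C3 by isopropanol, tartrate or hydroperoxide on the Lewis-acidic titanium centre or on work-up, with loss of material and of stereochemical purity.

The fallback sets out from 4 and comes back at 5. It removes the Lewis acid altogether. 4 is silylated (TBSCl, imidazole) to the silyl ether F11. Shi epoxidation with the D-fructose-derived ketone and KHSO5 at pH about 10.5 (MeCN–dimethoxymethane–aqueous K2CO3 buffer, 0 °C) gives the (2R,3R)-epoxy silyl ether F12. Bu4NF in THF at 0 °C then gives 5.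

**Step 15 (hydrogenation).** The tetrasubstituted, ester-conjugated enol ether may be too hindered and too electron-poor to bind the iridium centre, so that reduction stalls or the catalyst deactivates.

The fallback sets out from 23 and comes back at 26. It exchanges coordination control for surface control and moves the debenzylation forward. Hydrogenation over Pd/C (4 bar, EtOAc–EtOH) adds hydrogen from the face opposite the benzyl group, which is again the hydroxyl face, and removes both benzyl ethers, giving the bis-phenol oxolane ester F13. Excess LiAlH4 (THF, −20 to 0 °C, careful neutral work-up) then reduces the ester and cleaves the pivalate to give 26 directly.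

**Step 12 (homologation).** With an electron-rich aromatic aldehyde the aryl group may migrate in place of hydride, giving the branched formyl ester, and the Lewis acid may ionise the C2–O1 bond and erode the cis ring.

The fallback sets out from 16 and comes back at 17. The lithium enolate of ethyl acetate (LDA, THF, −78 °C) adds to 16 and gives the β-hydroxy ester F14 as a mixture of carbinol epimers. Dess–Martin periodinane buffered with NaHCO3 oxidises it to 17.

## Further compounds

F1 | step 14 | diethyl (4S)-2-[(2R,3R)-2-[4-(benzyloxy)-3-methoxyphenyl]-3-{[(2,2-dimethylpropanoyl)oxy]methyl}-7-methoxy-2,3-dihydro-1-benzofuran-5-yl]-4-hydroxy-4,5-dihydrofuran-3,4-dicarboxylate | CCOC(=O)C1=C(c2cc(OC)c3c(c2)[C@H](COC(=O)C(C)(C)C)[C@H](c2ccc(OCc4ccccc4)c(OC)c2)O3)OC[C@]1(O)C(=O)OCC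
F2 | step 14 | diethyl (2R,3R,4S)-2-[(2R,3R)-2-[4-(benzyloxy)-3-methoxyphenyl]-3-{[(2,2-dimethylpropanoyl)oxy]methyl}-7-methoxy-2,3-dihydro-1-benzofuran-5-yl]-4-hydroxyoxolane-3,4-dicarboxylate (all-cis carbon substituents) | CCOC(=O)[C@@H]1[C@H](c2cc(OC)c3c(c2)[C@H](COC(=O)C(C)(C)C)[C@H](c2ccc(OCc4ccccc4)c(OC)c2)O3)OC[C@]1(O)C(=O)OCC
F3 | step 14 | ethyl (2R,3R,4R)-2-[(2R,3R)-2-[4-(benzyloxy)-3-methoxyphenyl]-3-{[(2,2-dimethylpropanoyl)oxy]methyl}-7-methoxy-2,3-dihydro-1-benzofuran-5-yl]-4-hydroxy-4-(hydroxymethyl)oxolane-3-carboxylate | CCOC(=O)[C@@H]1[C@H](c2cc(OC)c3c(c2)[C@H](COC(=O)C(C)(C)C)[C@H](c2ccc(OCc4ccccc4)c(OC)c2)O3)OC[C@]1(O)CO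
F4 | step 14 | primary p-toluenesulfonate of F3 (configuration as in F3) | CCOC(=O)[C@@H]1[C@H](c2cc(OC)c3c(c2)[C@H](COC(=O)C(C)(C)C)[C@H](c2ccc(OCc4ccccc4)c(OC)c2)O3)OC[C@]1(O)COS(=O)(=O)c1ccc(C)cc1
F5 | step 14 | ethyl 6-[(2R,3R)-2-[4-(benzyloxy)-3-methoxyphenyl]-3-{[(2,2-dimethylpropanoyl)oxy]methyl}-7-methoxy-2,3-dihydro-1-benzofuran-5-yl]-1,5-dioxaspiro[2.4]heptane-7-carboxylate (spiro-epoxide from F4, configuration as in the SMILES) | CCOC(=O)[C@@H]1[C@H](c2cc(OC)c3c(c2)[C@H](COC(=O)C(C)(C)C)[C@H](c2ccc(OCc4ccccc4)c(OC)c2)O3)OC[C@]12CO2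
F6 | step 14 | [4-(benzyloxy)-3-methoxyphenyl]magnesium bromide | COc1cc([Mg]Br)ccc1OCc1ccccc1
F7 | step 9 | 2-{[4-(benzyloxy)-3-methoxyphenyl]methoxy}-1-bromo-5-(dimethoxymethyl)-3-methoxybenzene | COC(OC)c1cc(OC)c(OCc2ccc(OCc3ccccc3)c(OC)c2)c(Br)c1
F8 | step 9 | tert-butyl [2-{[4-(benzyloxy)-3-methoxyphenyl]methoxy}-5-(dimethoxymethyl)-3-methoxyphenyl]acetate | COC(OC)c1cc(OC)c(OCc2ccc(OCc3ccccc3)c(OC)c2)c(CC(=O)OC(C)(C)C)c1
F9 | step 9 | tert-butyl [2-{[4-(benzyloxy)-3-methoxyphenyl]methoxy}-5-(dimethoxymethyl)-3-methoxyphenyl](diazo)acetate | COC(OC)c1cc(OC)c(OCc2ccc(OCc3ccccc3)c(OC)c2)c(C(=[N+]=[N-])C(=O)OC(C)(C)C)c1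
F10 | step 9 | tert-butyl (2R,3S)-2-[4-(benzyloxy)-3-methoxyphenyl]-5-(dimethoxymethyl)-7-methoxy-2,3-dihydro-1-benzofuran-3-carboxylate (cis) | COC(OC)c1cc(OC)c2c(c1)[C@H](C(=O)OC(C)(C)C)[C@H](c1ccc(OCc3ccccc3)c(OC)c1)O2
F11 | step 3 | {[(2E)-3-[4-(benzyloxy)-3-methoxyphenyl]prop-2-en-1-yl]oxy}(tert-butyl)dimethylsilane | CC(C)(C)[Si](C)(C)OC/C=C/c1ccc(OCc2ccccc2)c(OC)c1
F12 | step 3 | {[(2R,3R)-3-[4-(benzyloxy)-3-methoxyphenyl]oxiran-2-yl]methoxy}(tert-butyl)dimethylsilane | CC(C)(C)[Si](C)(C)OC[C@H]1O[C@@H]1c1ccc(OCc2ccccc2)c(OC)c1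
F13 | step 15 | ethyl (2R,3R,4S)-4-hydroxy-4-[(4-hydroxy-3-methoxyphenyl)methyl]-2-[(2R,3R)-2-(4-hydroxy-3-methoxyphenyl)-3-{[(2,2-dimethylpropanoyl)oxy]methyl}-7-methoxy-2,3-dihydro-1-benzofuran-5-yl]oxolane-3-carboxylate | CCOC(=O)[C@@H]1[C@H](c2cc(OC)c3c(c2)[C@H](COC(=O)C(C)(C)C)[C@H](c2ccc(O)c(OC)c2)O3)OC[C@]1(O)Cc1ccc(O)c(OC)c1
F14 | step 12 | ethyl 3-[(2R,3R)-2-[4-(benzyloxy)-3-methoxyphenyl]-3-{[(2,2-dimethylpropanoyl)oxy]methyl}-7-methoxy-2,3-dihydro-1-benzofuran-5-yl]-3-hydroxypropanoate (both carbinol epimers) | CCOC(=O)CC(O)c1cc(OC)c2c(c1)[C@H](COC(=O)C(C)(C)C)[C@H](c1ccc(OCc3ccccc3)c(OC)c1)O2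
A1 | alternative 1 | bis(tert-butyldimethylsilyl) ether of the cis-2-aryl-3-(hydroxymethyl)-4-methylideneoxolane whose aryl group is the O-benzylated cis-dihydrobenzofuran | C=C2CO[C@@H](c3cc(OC)c4c(c3)[C@H](CO[Si](C)(C)C(C)(C)C)[C@H](c3ccc(OCc5ccccc5)c(OC)c3)O4)[C@H]2CO[Si](C)(C)C(C)(C)C
A2 | alternative 2 | fully silylated target skeleton with a cis methyl ester at C3 of ring D | COc1cc(C[C@@]2(O[Si](CC)(CC)CC)CO[C@@H](c3cc(OC)c4c(c3)[C@H](C(=O)OC)[C@H](c3ccc(O[Si](C)(C)C(C)(C)C)c(OC)c3)O4)[C@H]2CO[Si](C)(C)C(C)(C)C)ccc1O[Si](C)(C)C(C)(C)C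
A3 | alternative 3 | cis-2-aryl-3-{[tert-butyl(dimethyl)silyl]oxymethyl}-7-methoxy-2,3-dihydro-1-benzofuran with ring E as its p-toluenesulfonate and C5 unsubstituted | c1cc(OC)c2c(c1)[C@H](CO[Si](C)(C)C(C)(C)C)[C@H](c1ccc(OS(=O)(=O)c3ccc(C)cc3)c(OC)c1)O2
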